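**Strategy.** Locants are those of the target's spiro[5.5]undecane name. The route rests on spiro carbon C6, which lies between the tertiary carbinol C1 and the gem-dimethyl carbon C5 of ring A and carries the C7 vinyl and C11 methylene arms of ring B. In the key step a C1–C6 epoxide opens at C6 while the alkenyl carbon C7 of a cyclopentenyl silyl ether shifts from C11 to C6. This one semipinacol 1,2-shift expands a cyclopentene to the six-membered ring B, creates the quaternary spiro centre and fixes it relative to the C1 hydroxyl. The precursor is a 2,6,6-trimethylcyclohexene oxide bearing a 1-silyloxycyclopent-2-enyl group, its epoxide face set by the C3 hydroxyl of (4R,6R)-actinol.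

Key step: step 4

Locants used below: ring A = C1 (C(CH3)OH), C2, C3 (CHBr), C4, C5 (C(CH3)2), C6 (spiro); ring B = C6, C7=C8, C9 (carries the exocyclic CHBr), C10, C11. Intermediates are described with these target locants even where their own systematic name numbers differently.

Assumption: (4R,6R)-4-hydroxy-2,2,6-trimethylcyclohexanone (actinol) is taken as a purchasable chiral-pool ketone; its carbinol centre becomes C3 and is the only source of absolute configuration.

**Step 1**
Reactants: 1 (4R,6R)-4-hydroxy-2,2,6-trimethylcyclohexan-1-one (actinol)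
Product: 2 2,4,6-triisopropylbenzenesulfonyl hydrazone of 1 (C=N at future C6)
Conditions: TrisNHNH2 (1.05 equiv), conc. HCl (cat.), MeCN, rt
Reagents that add atoms: 2,4,6-triisopropylbenzenesulfonyl hydrazide, CC(C)c1cc(C(C)C)c(S(=O)(=O)NN)c(C(C)C)c1
Why: Hydrazone formation at the only carbonyl should proceed as for other 2,2,6-trimethylcyclohexanones; the carbinol centre (future C3) is untouched, and epimerisation at the methyl-bearing α-carbon would not matter because that carbon becomes sp2 in step 2.

**Step 2**
Reactants: 2 trisylhydrazone; 3 cyclopent-2-en-1-one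
Product: 7 (1R)-3,5,5-trimethyl-4-[1-(trimethylsilyloxy)cyclopent-2-en-1-yl]cyclohex-3-en-1-ol (both epimers at the silyloxy carbon), via vinyllithium 4 (not isolated), via dilithium dialkoxide 5 (not isolated), via bis-silyl ether 6 (not isolated)
Conditions: n-BuLi (3.3 equiv), THF, −78 → 0 °C; 3, −78 °C; TMSCl (4 equiv), −78 °C → rt; then K2CO3 (cat.), MeOH, 0 °C
Reagents that add atoms: chlorotrimethylsilane, C[Si](C)(C)Cl
Why: Shapiro reaction (the only α-hydrogen sits on the methyl-bearing carbon, so the C6 vinyllithium with the C1=C6 alkene forms), 1,2-addition to the enone carbonyl, silylation of both alkoxides and selective methanolysis of the unhindered secondary silyl ether; the new carbinol carbon (future C11) forms as both epimers, which converge when it becomes the carbonyl carbon in step 4.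

**Step 3**
Reactants: 7 homoallylic alcohol
Product: 8 (1S,3S,6R)-1,5,5-trimethyl-6-[1-(trimethylsilyloxy)cyclopent-2-en-1-yl]-7-oxabicyclo[4.1.0]heptan-3-ol (epoxide oxygen cis to the C3 hydroxyl)
Conditions: VO(acac)2 (5 mol %), TBHP (1.5 equiv, in decane), CH2Cl2, 0 °C → rt
Reagents that add atoms: tert-butyl hydroperoxide, CC(C)(C)OO
Why: Hydroxyl-directed epoxidation of a cyclohex-3-en-1-ol: the vanadium-bound C3 alkoxide should deliver oxygen to the tetrasubstituted C1=C6 alkene from its own face, setting C1 and C6, while the silylated tertiary carbinol cannot direct and the disubstituted cyclopentene alkene is left alone.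

**Step 4**
Reactants: 8 epoxy silyl ether
Product: 9 (6R,7S,9S)-7,9-dihydroxy-7,11,11-trimethylspiro[5.5]undec-4-en-1-one (target locants: C11 ketone, C7=C8 alkene, hydroxyls at C1 and C3)
Conditions: BF3·OEt2 (1.2 equiv), CH2Cl2, −78 °C; aq. NaHCO3
Reagents that add atoms: none
Why: Semipinacol rearrangement of a 2,3-epoxy alcohol silyl ether: BF3 binds the epoxide oxygen, the C6–O bond ionises, and the alkenyl carbon C7 migrates from the silyloxy carbon C11 to C6 through a bridged, cyclopropylcarbinyl-like transition state while the silyloxy lone pair turns C11 into the ketone and the silyl group is lost. Ring B is thus closed not by cyclisation but by a suprafacial 1,2-carbon shift that inserts C6 into the five-membered ring (five-to-six ring expansion). C6 is formed with inversion because C7 enters anti to the departing epoxide oxygen, so the C7 arm ends trans and the C11 carbonyl arm cis to the C1 hydroxyl; C1 keeps the configuration given in step 3, so both centres derive from C3. The step needs C6–O rather than C1–O cleavage and alkenyl (C7) rather than alkyl (C10) migration. The first should be secured by the push of the adjacent silyloxy group, π participation and relief of strain at C6, which is flanked by two fully substituted carbons; the second by the higher migratory aptitude of an sp2 carbon. The cis C3 hydroxyl cannot attack the epoxide from the rear and is tolerated.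

**Step 5**
Reactants: 9 spiro hydroxy ketone
Product: 10 4-methylbenzenesulfonyl hydrazone of 9 (C=N at C11, stereocentres as in 9)
Conditions: TsNHNH2 (1.5 equiv), PPTS (cat.), EtOH, 60 °C
Reagents that add atoms: p-toluenesulfonyl hydrazide, Cc1ccc(S(=O)(=O)NN)cc1
Why: Hydrazone formation at the only carbonyl; the α-carbon C6 is quaternary, so neither epimerisation nor conjugation of the C7=C8 alkene is possible, and the mildly acidic medium should avoid retro-aldol cleavage of the β-hydroxy ketone.

**Step 6**
Reactants: 10 tosylhydrazone
Product: 12 (1S,3S,6S)-1,5,5-trimethylspiro[5.5]undec-7-ene-1,3-diol, via tosylhydrazide 11 (not isolated)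
Conditions: catecholborane (4 equiv), CHCl3, 0 °C; then NaOAc·3H2O, reflux
Reagents that add atoms: none
Why: Mild Wolff–Kishner-type deoxygenation (hydride addition to C=N, then base-induced loss of sulfinate and N2) should turn the C11 carbonyl into the C11 methylene without touching the non-conjugated C7=C8 alkene or the three stereocentres.

**Step 7**
Reactants: 12 diol
Product: 13 (1S,3R,6S)-3-bromo-1,5,5-trimethylspiro[5.5]undec-7-en-1-ol
Conditions: CBr4 (1.5 equiv), PPh3 (1.6 equiv), CH2Cl2, 0 °C → rt
Reagents that add atoms: tetrabromomethane, BrC(Br)(Br)Br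
Why: Appel reaction: only the secondary C3 hydroxyl is activated (the hindered tertiary C1 hydroxyl is not), and bromide displaces it by SN2 with inversion, which places bromine trans to the C1 hydroxyl (3R); the cis C1 hydroxyl cannot close an oxetane from the same face.

**Step 8**
Reactants: 13 bromo alcohol
Product: 14 (6S,7S,9R)-9-bromo-7-hydroxy-7,11,11-trimethylspiro[5.5]undec-1-en-3-one (target locants: C9 ketone conjugated with C7=C8)
Conditions: Rh2(cap)4 (cap = caprolactamate, 1 mol %), TBHP (70% in water, 5 equiv), ClCH2CH2Cl, 40 °C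
Reagents that add atoms: tert-butyl hydroperoxide, CC(C)(C)OO
Why: Dirhodium-catalysed allylic oxidation: C9 is the only allylic carbon bearing hydrogen (the other allylic position is the quaternary C6), so its methylene should be oxidised to the ketone of a 4,4-disubstituted cyclohex-2-enone under neutral conditions that spare the secondary bromide and the tertiary alcohol.

**Step 9**
Reactants: 14 enone
Product: 15 (1S,3R,6S,9E)-3-bromo-9-(bromomethylidene)-1,5,5-trimethylspiro[5.5]undec-7-en-1-ol (target)
Conditions: Ph3PCH2Br+ Br− (2.0 equiv), NaN(SiMe3)2 (1.9 equiv), THF, −78 °C; then 14, −78 °C → rt; chromatographic removal of the (Z)-isomer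
Reagents that add atoms: (bromomethyl)triphenylphosphonium bromide, BrC[P+](c1ccccc1)(c1ccccc1)c1ccccc1.[Br-]
Why: Wittig bromomethylenation of the enone carbonyl with Ph3P=CHBr, generated with a slight deficit of base so that no C1 alkoxide (vinylogous retro-aldol) forms; the (E)-alkene (bromine syn to C10) is expected together with its (Z)-isomer, from which it is separated.

**Compound list**
1 | (4R,6R)-4-hydroxy-2,2,6-trimethylcyclohexan-1-one (actinol) | CC1(C)C[C@H](O)C[C@@H](C)C1=O | starting material
2 | 2,4,6-triisopropylbenzenesulfonyl hydrazone of 1 | CC1(C)C[C@H](O)C[C@@H](C)C1=NNS(=O)(=O)c2c(C(C)C)cc(C(C)C)cc2C(C)C | intermediate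
3 | cyclopent-2-en-1-one | O=C1C=CCC1 | starting material
4 | lithium (R)-4-lithio-3,5,5-trimethylcyclohex-3-en-1-olate (vinyllithium) | CC1(C)C[C@H](O[Li])CC(C)=C1[Li] | intermediate
5 | dilithium dialkoxide from addition of 4 to 3 | CC1(C)C[C@H](O[Li])CC(C)=C1C2(O[Li])C=CCC2 | intermediate
6 | bis(trimethylsilyl) ether of the adduct | CC1(C)C[C@H](O[Si](C)(C)C)CC(C)=C1C2(O[Si](C)(C)C)C=CCC2 | intermediate
7 | (1R)-3,5,5-trimethyl-4-[1-(trimethylsilyloxy)cyclopent-2-en-1-yl]cyclohex-3-en-1-ol (both epimers at the silyloxy carbon) | CC1(C)C[C@H](O)CC(C)=C1C2(O[Si](C)(C)C)C=CCC2 | intermediate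
8 | (1S,3S,6R)-1,5,5-trimethyl-6-[1-(trimethylsilyloxy)cyclopent-2-en-1-yl]-7-oxabicyclo[4.1.0]heptan-3-ol (epoxide cis to the hydroxyl) | CC1(C)C[C@H](O)C[C@]2(C)O[C@]12C3(O[Si](C)(C)C)C=CCC3 | intermediate
9 | (6R,7S,9S)-7,9-dihydroxy-7,11,11-trimethylspiro[5.5]undec-4-en-1-one | CC1(C)C[C@H](O)C[C@](C)(O)[C@@]12C=CCCC2=O | intermediate
10 | 4-methylbenzenesulfonyl hydrazone of 9 | CC1(C)C[C@H](O)C[C@](C)(O)[C@@]12C=CCCC2=NNS(=O)(=O)c3ccc(C)cc3 | intermediate
11 | N′-alkyl tosylhydrazide from reduction of the C=N bond of 10 (boron-bound in the flask, C11 configuration undefined) | CC1(C)C[C@H](O)C[C@](C)(O)[C@@]12C=CCCC2NNS(=O)(=O)c3ccc(C)cc3 | intermediate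
12 | (1S,3S,6S)-1,5,5-trimethylspiro[5.5]undec-7-ene-1,3-diol | CC1(C)C[C@H](O)C[C@](C)(O)[C@@]12C=CCCC2 | intermediate
13 | (1S,3R,6S)-3-bromo-1,5,5-trimethylspiro[5.5]undec-7-en-1-ol | CC1(C)C[C@@H](Br)C[C@](C)(O)[C@@]12C=CCCC2 | intermediate
14 | (6S,7S,9R)-9-bromo-7-hydroxy-7,11,11-trimethylspiro[5.5]undec-1-en-3-one | CC1(C)C[C@@H](Br)C[C@](C)(O)[C@@]12C=CC(=O)CC2 | intermediate
15 | (1S,3R,6S,9E)-3-bromo-9-(bromomethylidene)-1,5,5-trimethylspiro[5.5]undec-7-en-1-ol | CC1(C)C[C@@H](Br)C[C@](C)(O)[C@@]12C=C/C(=C/Br)CC2 | target

**Total step count:** 9. **Longest linear sequence:** 9 steps (from 1).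

**Steps most likely to fail**

1. Step 4 (key step). Ionisation of the epoxide at the methyl-bearing C1 instead of C6, or migration of the saturated carbon C10 in place of the alkenyl carbon C7, would divert the cation to elimination, ring-A contraction or a regioisomeric enone. Fallback (sets out from 2, returns at 9): the migrating carbon is made a vinylsilane so that C6 attacks it ipso with β-silyl stabilisation, which strengthens both the assistance to C6–O cleavage and the preference for the alkenyl shift. The vinyllithium 4 from 2 is added to the known 2-(trimethylsilyl)cyclopent-2-en-1-one F1 in place of 3 and silylated as in step 2 to the bis-silyl ether F2. Methanolysis of the secondary silyl ether gives the alcohol F3, and directed epoxidation as in step 3 gives the epoxide F4. BF3·OEt2 at −78 °C should then give the C7-silylated spiro ketone F5, and protodesilylation of the vinylsilane (CF3CO2H, CH2Cl2, 0 °C) returns to 9.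

2. Step 9. Poor control of alkene geometry in the olefination of an enone whose two flanking carbons differ little in size. Fallback (sets out from 14, returns at 15): Corey–Fuchs-type dibromoolefination of 14 (CBr4, PPh3, toluene, 80 °C) gives the 1,1-dibromodiene F6. Stereoselective hydrodebromination (Pd(PPh3)4 cat., Bu3SnH, toluene, rt) follows, in which the palladium catalyst should insert into the less hindered C–Br bond syn to the planar vinylic C8–H. Its replacement by hydrogen leaves the bromine syn to C10, which is the (E)-isomer 15.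

3. Step 6. Slow hydride delivery to the hindered hydrazone, or skeletal rearrangement of the homoallylic C11 intermediate (1,2-vinyl shift with ring contraction) during loss of nitrogen. Fallback (sets out from 9, replaces steps 5 and 6, returns at 12): thioketalisation of 9 (ethane-1,2-dithiol, BF3·OEt2, CH2Cl2, 0 °C) gives the dithiolane F7. Desulfurisation with acetone-deactivated Raney nickel (Ni) in EtOH at rt, chosen to spare the hindered C7=C8 alkene, then gives 12.

**Further compounds**
F1 | step 4 | 2-(trimethylsilyl)cyclopent-2-en-1-one | C[Si](C)(C)C1=CCCC1=O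
F2 | step 4 | bis(trimethylsilyl) ether of the adduct of 4 and F1 | CC1(C)C[C@H](O[Si](C)(C)C)CC(C)=C1C2(O[Si](C)(C)C)C([Si](C)(C)C)=CCC2
F3 | step 4 | (1R)-3,5,5-trimethyl-4-[2-(trimethylsilyl)-1-(trimethylsilyloxy)cyclopent-2-en-1-yl]cyclohex-3-en-1-ol | CC1(C)C[C@H](O)CC(C)=C1C2(O[Si](C)(C)C)C([Si](C)(C)C)=CCC2
F4 | step 4 | epoxide of F3 across C1–C6, cis to the C3 hydroxyl | CC1(C)C[C@H](O)C[C@]2(C)O[C@]12C3(O[Si](C)(C)C)C([Si](C)(C)C)=CCC3
F5 | step 4 | 7,9-dihydroxy-7,11,11-trimethyl-5-(trimethylsilyl)spiro[5.5]undec-4-en-1-one (stereocentres as in 9) | CC1(C)C[C@H](O)C[C@](C)(O)[C@@]12C([Si](C)(C)C)=CCCC2=O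
F6 | step 9 | 9-bromo-3-(dibromomethylidene)-7,11,11-trimethylspiro[5.5]undec-1-en-7-ol (stereocentres as in 14) | CC1(C)C[C@@H](Br)C[C@](C)(O)[C@@]12C=CC(=C(Br)Br)CC2
F7 | step 6 | 1,3-dithiolane of 9 at C11 | CC1(C)C[C@H](O)C[C@](C)(O)[C@@]12C=CCCC23SCCS3
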